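**Plan**

- Numbering used throughout (hexahydronaphthalene core): ring A = C4a, C5–C8, C8a (C5=C6, side chain on C7); ring B = C1–C4, C4a, C8a (methyl on C2, C2=C3, alkenyl arm on C4, CO2H on C4a).
- Retrosynthetic cuts, in order: the two ester O–CH3 bonds; C2–CH3 (enol triflate); C4a–C4 with C4a–C2 re-formed, which contracts ring B to a four-membered carbinol ring (C1, C2, C4a, C8a); the diene C–C bond of the arm (Stille); C2–C4a back to C2–C6 (1,3-acyl shift); C1–C8a and C2–C6 (Diels–Alder); ring A (Michael/aldol).
- Forward: ring A first (citronellal + methyl vinyl ketone, then dienyl triflate, then diene ester); a bicyclo[2.2.2]octenone by [4+2] across C6/C8a; light moves the acyl carbon C2 from C6 to C4a to give a cis-fused cyclobutanone; the trans-cyclohexane fragment is joined through a stannylvinyl carbinol; ring B then arises by two-carbon ring expansion; methylation and ester cleavage finish.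
- Enabling feature: in ring B the angular ester carbon C4a is 1,3 to C2 (a latent ketone) and C4 is the β-carbon of the enone C2(=O)–C3=C4. A C2 alkoxide on the strained C1–C2–C4a–C8a ring can therefore release C4a as an ester enolate (retro-aldol), which recloses on C4 (Michael).
- Stereochemistry: side-chain C2' from (S)-citronellal; C7 by organocatalyst control; C8a by anti-facial Diels–Alder; C4a (cis fusion) and C4 in the ring expansion; (E)-trisubstituted alkene by syn carboalumination; trans-cyclohexane from the trans aldehyde.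

Key step: step 10

Remark: compounds 1, 2, 8, 12 and 16 and both antipodes of the prolinol silyl ether catalyst are taken as commercially available. The carbinol centre made in step 8 is drawn as the epimer expected from attack on the face away from ring A; either epimer serves, because this centre is lost in step 10.

**Step 1**
Reactants: 1 (S)-citronellal; 2 methyl vinyl ketone
Product: 4 (4R)-4-[(2S)-6-methylhept-5-en-2-yl]cyclohex-2-en-1-one, via keto aldehyde Michael adduct 3 (not isolated)
Conditions: (R)-2-[diphenyl(trimethylsilyloxy)methyl]pyrrolidine (10 mol %), ethyl 3,4-dihydroxybenzoate (20 mol %), neat, 4 °C; then LiOH (cat.), iPrOH, rt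
Reagents that add atoms: none
Why: Enamine-catalysed Michael addition of the aldehyde to the enone, in which the bulky silyloxydiphenylmethyl group shields one enamine face so that catalyst control should set the new α-centre (future C7) as R, followed by intramolecular aldol condensation (Robinson-type annulation) that leaves the citronellal centre untouched.

**Step 2**
Reactants: 4 (4R)-4-[(2S)-6-methylhept-5-en-2-yl]cyclohex-2-en-1-one
Product: 6 (4R)-4-[(2S)-6-methylhept-5-en-2-yl]cyclohexa-1,5-dien-1-yl trifluoromethanesulfonate, via lithium cross-conjugated dienolate 5 (not isolated)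
Conditions: LiN(iPr)2, THF, −78 °C; PhNTf2, −78 → 0 °C; aq. NH4Cl
Reagents that add atoms: N-phenylbis(trifluoromethanesulfonimide) (PhNTf2), O=S(=O)(N(c1ccccc1)S(=O)(=O)C(F)(F)F)C(F)(F)F
Why: Kinetic α'-deprotonation of the enone gives the cross-conjugated dienolate, which is O-sulfonylated to the 2-triflyloxy-1,3-diene (enol triflate formation) without touching C7.

**Step 3**
Reactants: 6 (4R)-4-[(2S)-6-methylhept-5-en-2-yl]cyclohexa-1,5-dien-1-yl trifluoromethanesulfonate
Product: 7 methyl (4R)-4-[(2S)-6-methylhept-5-en-2-yl]cyclohexa-1,5-diene-1-carboxylate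
Conditions: Pd(OAc)2 (5 mol %), PPh3, CO (1 atm), MeOH, Et3N, DMF, rt; used at once
Reagents that add atoms: carbon monoxide, [C-]#[O+]; methanol, CO
Why: Palladium-catalysed methoxycarbonylation of the dienyl triflate (oxidative addition, CO insertion, methanolysis) should give the cross-conjugated diene ester, which is carried on directly because 2-carboalkoxy-1,3-dienes dimerise on standing.

**Step 4**
Reactants: 7 methyl (4R)-4-[(2S)-6-methylhept-5-en-2-yl]cyclohexa-1,5-diene-1-carboxylate; 8 1,1-diethoxyethene
Product: 10 methyl 5-oxo-8-[(2S)-6-methylhept-5-en-2-yl]bicyclo[2.2.2]oct-2-ene-2-carboxylate (side chain syn to the alkene bridge), via diethyl ketal cycloadduct 9 (not isolated)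
Conditions: 8 (3 equiv), toluene, trace Et3N, 70 °C; then 1 M HCl, THF, rt
Reagents that add atoms: water, O
Why: Inverse-electron-demand Diels–Alder reaction of the electron-poor 2-carboalkoxydiene with the ketene acetal, in which the nucleophilic CH2 bonds to the ester β-carbon C8a and the acetal carbon to C6 ("para" orientation) on the diene face anti to the C7 side chain, which sets C8a, followed by mild ketal hydrolysis to the β,γ-unsaturated ketone.

**Step 5**
Reactants: 10 methyl 5-oxo-8-[(2S)-6-methylhept-5-en-2-yl]bicyclo[2.2.2]oct-2-ene-2-carboxylate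
Product: 11 methyl cis-8-oxo-4-[(2S)-6-methylhept-5-en-2-yl]bicyclo[4.2.0]oct-2-ene-1-carboxylate (four-membered ring anti to the side chain)
Conditions: hν (300 nm, Pyrex), degassed benzene (0.01 M), rt, to partial conversion; recovered 10 recycled
Reagents that add atoms: none
Why: Direct n→π* excitation of the β,γ-unsaturated ketone triggers the photochemical 1,3-acyl shift (Norrish type 1 cleavage to an acyl/allyl radical pair, recombination at the ester-bearing γ-carbon C4a), which is suprafacial and so should deliver the cis-fused cyclobutanone with the quaternary C4a and the C5=C6 alkene in place.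

**Step 6**
Reactants: 12 methyl trans-4-formylcyclohexane-1-carboxylate
Product: 13 methyl trans-4-ethynylcyclohexane-1-carboxylate
Conditions: dimethyl (1-diazo-2-oxopropyl)phosphonate, K2CO3, MeOH, rt
Reagents that add atoms: dimethyl (1-diazo-2-oxopropyl)phosphonate, COP(=O)(OC)C(=[N+]=[N-])C(C)=O
Why: Seyferth–Gilbert homologation under mild carbonate conditions converts the aldehyde into the terminal alkyne, and the 1,4-trans (diequatorial) arrangement is the thermodynamic one and is kept.

**Step 7**
Reactants: 13 methyl trans-4-ethynylcyclohexane-1-carboxylate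
Product: 15 methyl trans-4-[(1E)-1-iodoprop-1-en-2-yl]cyclohexane-1-carboxylate, via alkenyldimethylalane 14 (not isolated)
Conditions: Me3Al (3 equiv), Cp2ZrCl2 (20 mol %), CH2Cl2, −20 °C → rt; then I2, THF, −30 → 0 °C
Reagents that add atoms: trimethylaluminium, C[Al](C)C; iodine, II
Why: Negishi zirconium-catalysed carboalumination adds methyl and aluminium syn across the alkyne with aluminium at the terminus, and iodinolysis with retention should give the (E)-trisubstituted alkenyl iodide (one extra equivalent of Me3Al complexes the ester).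

**Step 8**
Reactants: 11 methyl cis-8-oxo-4-[(2S)-6-methylhept-5-en-2-yl]bicyclo[4.2.0]oct-2-ene-1-carboxylate; 16 (E)-1,2-bis(tributylstannyl)ethene
Product: 18 methyl cis-8-hydroxy-4-[(2S)-6-methylhept-5-en-2-yl]-8-[(E)-2-(tributylstannyl)ethenyl]bicyclo[4.2.0]oct-2-ene-1-carboxylate, via (E)-2-(tributylstannyl)ethenyllithium 17 (not isolated)
Conditions: 16, nBuLi (1.0 equiv), THF, −78 °C; then 11, −78 °C; AcOH quench at −78 °C
Reagents that add atoms: none
Why: Tin–lithium exchange at one terminus of the bis-stannane gives the (E)-β-stannylvinyllithium, which should add 1,2 to the strained, highly electrophilic cyclobutanone in preference to the hindered ester, and the cold acidic quench avoids premature retro-aldol opening of the lithium alkoxide.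

**Step 9**
Reactants: 18 methyl cis-8-hydroxy-4-[(2S)-6-methylhept-5-en-2-yl]-8-[(E)-2-(tributylstannyl)ethenyl]bicyclo[4.2.0]oct-2-ene-1-carboxylate; 15 methyl trans-4-[(1E)-1-iodoprop-1-en-2-yl]cyclohexane-1-carboxylate
Product: 19 methyl cis-8-hydroxy-8-[(1E,3E)-4-(trans-4-methoxycarbonylcyclohexyl)penta-1,3-dien-1-yl]-4-[(2S)-6-methylhept-5-en-2-yl]bicyclo[4.2.0]oct-2-ene-1-carboxylate
Conditions: Pd2(dba)3 (2.5 mol %), AsPh3 (20 mol %), CuI (10 mol %), DMF, rt → 40 °C; chromatography on Et3N-deactivated silica
Reagents that add atoms: none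
Why: Stille cross-coupling of the alkenylstannane with the alkenyl iodide under neutral conditions joins the two fragments with retention of both alkene geometries and tolerates the tertiary alcohol and both esters.

**Step 10**
Reactants: 19 methyl cis-8-hydroxy-8-[(1E,3E)-4-(trans-4-methoxycarbonylcyclohexyl)penta-1,3-dien-1-yl]-4-[(2S)-6-methylhept-5-en-2-yl]bicyclo[4.2.0]oct-2-ene-1-carboxylate
Product: 23 methyl (4R,4aR,7R,8aR)-4-[(1E)-2-(trans-4-methoxycarbonylcyclohexyl)prop-1-en-1-yl]-7-[(2S)-6-methylhept-5-en-2-yl]-2-(trifluoromethanesulfonyloxy)-1,4,4a,7,8,8a-hexahydronaphthalene-4a-carboxylate, via lithium cyclobutoxide 20 (not isolated), via ring-opened lithium ester dienolate 21 (not isolated), via ring-expanded lithium enolate 22 (not isolated)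
Conditions: LiN(SiMe3)2 (1.1 equiv), THF (0.01 M), −78 → 0 °C; then PhNTf2, −78 → 0 °C; aq. NH4Cl
Reagents that add atoms: N-phenylbis(trifluoromethanesulfonimide) (PhNTf2), O=S(=O)(N(c1ccccc1)S(=O)(=O)C(F)(F)F)C(F)(F)F
Why: Deprotonation gives the 1-dienylcyclobutoxide 20, whose strained C2–C4a bond breaks in the retro-aldol sense (the ring strain is released and the leaving carbanion is an ester enolate further stabilised by the C5=C6 alkene) to give 21, and the enolate carbon C4a then adds to the β-carbon C4 of the new dienone, so that C4a has moved from C2 to C4 and the four-membered ring (C1, C2, C4a, C8a) has become ring B. The closest known reaction type is the alkoxide-accelerated [1,3] shift of 1-vinylcyclobutanols that carry a carbanion-stabilising group at the adjacent ring carbon (two-carbon ring expansion of cyclobutanones to cyclohexanones). Ring B closes in a 6-endo-trig Michael mode, and α-attack of the dienolate with 1,4- rather than 1,6-addition is the only combination that gives an unstrained six-membered ring. At C4a the three-atom tether hangs from C8a on the face set in step 4 and can reach only that face of the planar enolate, hence the cis ring fusion; at C4 the (E)-enone places the alkenyl residue outside the forming ring (pseudo-equatorial), and a lithium-bridged endo-type arrangement with the ester enolate over the enone should put it cis to the ester. The regiodefined enolate 22 (C2=C3) is trapped in situ as the enol triflate, which fixes the position of the ring B alkene, and high dilution suppresses intermolecular proton transfer to 21.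

**Step 11**
Reactants: 23 methyl (4R,4aR,7R,8aR)-4-[(1E)-2-(trans-4-methoxycarbonylcyclohexyl)prop-1-en-1-yl]-7-[(2S)-6-methylhept-5-en-2-yl]-2-(trifluoromethanesulfonyloxy)-1,4,4a,7,8,8a-hexahydronaphthalene-4a-carboxylate
Product: 24 methyl (4S,4aR,7R,8aR)-4-[(1E)-2-(trans-4-methoxycarbonylcyclohexyl)prop-1-en-1-yl]-2-methyl-7-[(2S)-6-methylhept-5-en-2-yl]-1,4,4a,7,8,8a-hexahydronaphthalene-4a-carboxylate
Conditions: MeZnCl (2 equiv), Pd(PPh3)4 (5 mol %), THF, 50 °C
Reagents that add atoms: methylzinc chloride, C[Zn]Cl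
Why: Negishi cross-coupling of the enol triflate with the methylzinc reagent installs the C2 methyl group without moving the alkene and tolerates both esters.

**Step 12**
Reactants: 24 methyl (4S,4aR,7R,8aR)-4-[(1E)-2-(trans-4-methoxycarbonylcyclohexyl)prop-1-en-1-yl]-2-methyl-7-[(2S)-6-methylhept-5-en-2-yl]-1,4,4a,7,8,8a-hexahydronaphthalene-4a-carboxylate
Product: 25 (4S,4aR,7R,8aR)-4-[(1E)-2-(trans-4-carboxycyclohexyl)prop-1-en-1-yl]-2-methyl-7-[(2S)-6-methylhept-5-en-2-yl]-1,4,4a,7,8,8a-hexahydronaphthalene-4a-carboxylic acid (target)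
Conditions: NaSEt (8 equiv), DMF, 90 °C; then dilute HCl to pH 3, 0 °C
Reagents that add atoms: none
Why: SN2 demethylation by ethanethiolate cleaves both methyl esters at the O–CH3 bond, so the hindered angular ester is no obstacle and no stereocentre or alkene is touched (the trans cyclohexane acid is also the thermodynamic epimer).

**Compound list**

1 | (S)-citronellal, (3S)-3,7-dimethyloct-6-enal | CC(C)=CCC[C@H](C)CC=O | starting material
2 | methyl vinyl ketone | CC(=O)C=C | starting material
3 | (2R)-2-[(2S)-6-methylhept-5-en-2-yl]-5-oxohexanal | CC(C)=CCC[C@H](C)[C@H](C=O)CCC(C)=O | intermediate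
4 | (4R)-4-[(2S)-6-methylhept-5-en-2-yl]cyclohex-2-en-1-one | CC(C)=CCC[C@H](C)[C@@H]1C=CC(=O)CC1 | intermediate
5 | lithium (4R)-4-[(2S)-6-methylhept-5-en-2-yl]cyclohexa-1,5-dien-1-olate | CC(C)=CCC[C@H](C)[C@@H]1C=CC([O-])=CC1.[Li+] | intermediate
6 | (4R)-4-[(2S)-6-methylhept-5-en-2-yl]cyclohexa-1,5-dien-1-yl trifluoromethanesulfonate | CC(C)=CCC[C@H](C)[C@@H]1C=CC(OS(=O)(=O)C(F)(F)F)=CC1 | intermediate
7 | methyl (4R)-4-[(2S)-6-methylhept-5-en-2-yl]cyclohexa-1,5-diene-1-carboxylate | CC(C)=CCC[C@H](C)[C@@H]1C=CC(C(=O)OC)=CC1 | intermediate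
8 | 1,1-diethoxyethene (ketene diethyl acetal) | C=C(OCC)OCC | starting material
9 | methyl 5,5-diethoxy-8-[(2S)-6-methylhept-5-en-2-yl]bicyclo[2.2.2]oct-2-ene-2-carboxylate (side chain syn to the alkene bridge) | CC(C)=CCC[C@H](C)[C@@H]1[C@@H]2C=C(C(=O)OC)[C@@H](CC2(OCC)OCC)C1 | intermediate
10 | methyl 5-oxo-8-[(2S)-6-methylhept-5-en-2-yl]bicyclo[2.2.2]oct-2-ene-2-carboxylate (side chain syn to the alkene bridge) | CC(C)=CCC[C@H](C)[C@@H]1[C@@H]2C=C(C(=O)OC)[C@@H](CC2=O)C1 | intermediate
11 | methyl cis-8-oxo-4-[(2S)-6-methylhept-5-en-2-yl]bicyclo[4.2.0]oct-2-ene-1-carboxylate (four-membered ring anti to the side chain) | CC(C)=CCC[C@H](C)[C@@H]1C=C[C@]2(C(=O)OC)[C@@H](CC2=O)C1 | intermediate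
12 | methyl trans-4-formylcyclohexane-1-carboxylate | O=C[C@H]1CC[C@H](C(=O)OC)CC1 | starting material
13 | methyl trans-4-ethynylcyclohexane-1-carboxylate | C#C[C@H]1CC[C@H](C(=O)OC)CC1 | intermediate
14 | methyl trans-4-[(1E)-1-(dimethylalumanyl)prop-1-en-2-yl]cyclohexane-1-carboxylate | C[Al](C)/C=C(\C)[C@H]1CC[C@H](C(=O)OC)CC1 | intermediate
15 | methyl trans-4-[(1E)-1-iodoprop-1-en-2-yl]cyclohexane-1-carboxylate | I/C=C(\C)[C@H]1CC[C@H](C(=O)OC)CC1 | intermediate
16 | (E)-1,2-bis(tributylstannyl)ethene | CCCC[Sn](CCCC)(CCCC)/C=C/[Sn](CCCC)(CCCC)CCCC | starting material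
17 | (E)-2-(tributylstannyl)ethenyllithium | [Li]/C=C/[Sn](CCCC)(CCCC)CCCC | intermediate
18 | methyl cis-8-hydroxy-4-[(2S)-6-methylhept-5-en-2-yl]-8-[(E)-2-(tributylstannyl)ethenyl]bicyclo[4.2.0]oct-2-ene-1-carboxylate (hydroxyl on the face towards ring A) | CC(C)=CCC[C@H](C)[C@@H]1C=C[C@]2(C(=O)OC)[C@@H](C[C@@]2(O)/C=C/[Sn](CCCC)(CCCC)CCCC)C1 | intermediate
19 | methyl cis-8-hydroxy-8-[(1E,3E)-4-(trans-4-methoxycarbonylcyclohexyl)penta-1,3-dien-1-yl]-4-[(2S)-6-methylhept-5-en-2-yl]bicyclo[4.2.0]oct-2-ene-1-carboxylate | CC(C)=CCC[C@H](C)[C@@H]1C=C[C@]2(C(=O)OC)[C@@H](C[C@@]2(O)/C=C/C=C(\C)[C@H]2CC[C@H](C(=O)OC)CC2)C1 | intermediate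
20 | lithium alkoxide of 19 | CC(C)=CCC[C@H](C)[C@@H]1C=C[C@]2(C(=O)OC)[C@@H](C[C@@]2([O-])/C=C/C=C(\C)[C@H]2CC[C@H](C(=O)OC)CC2)C1.[Li+] | intermediate
21 | ring-opened lithium ester dienolate: ring A ester enolate at C4a carrying on C8a the 2-oxo-(3E,5E)-dienyl arm | CC(C)=CCC[C@H](C)[C@@H]1C=CC(=C([O-])OC)[C@@H](CC(=O)/C=C/C=C(\C)[C@H]2CC[C@H](C(=O)OC)CC2)C1.[Li+] | intermediate
22 | ring-expanded lithium enolate (C2–O, C2=C3; cis-fused; same configuration as 23) | CC(C)=CCC[C@H](C)[C@@H]1C=C[C@]2(C(=O)OC)[C@@H](CC([O-])=C[C@H]2/C=C(\C)[C@H]2CC[C@H](C(=O)OC)CC2)C1.[Li+] | intermediate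
23 | methyl (4R,4aR,7R,8aR)-4-[(1E)-2-(trans-4-methoxycarbonylcyclohexyl)prop-1-en-1-yl]-7-[(2S)-6-methylhept-5-en-2-yl]-2-(trifluoromethanesulfonyloxy)-1,4,4a,7,8,8a-hexahydronaphthalene-4a-carboxylate | CC(C)=CCC[C@H](C)[C@@H]1C=C[C@]2(C(=O)OC)[C@@H](CC(OS(=O)(=O)C(F)(F)F)=C[C@H]2/C=C(\C)[C@H]2CC[C@H](C(=O)OC)CC2)C1 | intermediate
24 | methyl (4S,4aR,7R,8aR)-4-[(1E)-2-(trans-4-methoxycarbonylcyclohexyl)prop-1-en-1-yl]-2-methyl-7-[(2S)-6-methylhept-5-en-2-yl]-1,4,4a,7,8,8a-hexahydronaphthalene-4a-carboxylate | CC(C)=CCC[C@H](C)[C@@H]1C=C[C@]2(C(=O)OC)[C@@H](CC(C)=C[C@H]2/C=C(\C)[C@H]2CC[C@H](C(=O)OC)CC2)C1 | intermediate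
25 | (4S,4aR,7R,8aR)-4-[(1E)-2-(trans-4-carboxycyclohexyl)prop-1-en-1-yl]-2-methyl-7-[(2S)-6-methylhept-5-en-2-yl]-1,4,4a,7,8,8a-hexahydronaphthalene-4a-carboxylic acid | CC(C)=CCC[C@H](C)[C@@H]1C=C[C@]2(C(=O)O)[C@@H](CC(C)=C[C@H]2/C=C(\C)[C@H]2CC[C@H](C(=O)O)CC2)C1 | target

**Step count**

Total: 12 steps. Longest linear sequence: 10 steps (steps 1–5 and 8–12); steps 6 and 7 make the second fragment, which joins in step 9.

**Steps most likely to fail**

1. Step 5. The photostationary state may lie on the side of 10, because the acyl/allyl radical pair can recombine at the less hindered C6, and the cyclobutanone can be lost by secondary Norrish cleavage to ketene and diene 7. Fallback, setting out from 7 and coming back at 11: Lewis acid-catalysed stepwise [2+2] cycloaddition (Mukaiyama–Michael addition at C8a, then aldol-type closure at C4a) of 7 with commercial 1-(tert-butyldimethylsilyloxy)-1-methoxyethene (EtAlCl2 cat., CH2Cl2, −78 °C) should give the cyclobutanone silyl methyl ketal F1, and buffered aqueous acid (AcOH/THF/H2O) then unmasks ketone 11.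

2. Step 10. Facial selectivity at C4 in the Michael closure may be poor (an exo-type arrangement of the ester enolate would give the C4 epimer), or proton transfer may intercept the open enolate 21 before ring closure. Fallback, setting out from 11 and coming back at 23: addition of vinylmagnesium bromide to 11 gives the vinyl carbinol F2; the same alkoxide-triggered ring expansion (LiN(SiMe3)2, THF), now onto an unsubstituted vinyl ketone, followed by Me3SiCl gives the trimethylsilyl enol ether F3; Saegusa–Ito oxidation (Pd(OAc)2, MeCN) gives the cis-fused enone F4; copper-catalysed (CuBr·SMe2) conjugate addition of alkenylalane 14 from the convex face of the cis-fused bicycle (syn to the angular ester, anti to ring A), activation of the aluminium enolate with MeLi and trapping with PhNTf2 then lead to 23, so that C4 is set by substrate-controlled conjugate addition instead of by the ring closure.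

3. Step 8. The lithium alkoxide may open prematurely by retro-aldol cleavage (the four-membered ring would be lost before the diene is in place), or the basic vinyllithium may enolise the cyclobutanone. Fallback, setting out from 11 and coming back at 18: ethynylmagnesium bromide (THF, −78 °C; the more covalent magnesium alkoxide fragments less readily) gives the propargylic alcohol F5, and palladium-catalysed hydrostannation (Bu3SnH, PdCl2(PPh3)2, THF, 0 °C; syn addition with tin at the distal carbon) gives 18.

**Further compounds**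

F1 | step 5 | methyl cis-8-(tert-butyldimethylsilyloxy)-8-methoxy-4-[(2S)-6-methylhept-5-en-2-yl]bicyclo[4.2.0]oct-2-ene-1-carboxylate (mixture at the ketal carbon) | CC(C)=CCC[C@H](C)[C@@H]1C=C[C@]2(C(=O)OC)[C@@H](CC2(OC)O[Si](C)(C)C(C)(C)C)C1
F2 | step 10 | methyl cis-8-ethenyl-8-hydroxy-4-[(2S)-6-methylhept-5-en-2-yl]bicyclo[4.2.0]oct-2-ene-1-carboxylate | CC(C)=CCC[C@H](C)[C@@H]1C=C[C@]2(C(=O)OC)[C@@H](C[C@@]2(O)C=C)C1
F3 | step 10 | methyl cis-7-[(2S)-6-methylhept-5-en-2-yl]-2-(trimethylsilyloxy)-1,4,4a,7,8,8a-hexahydronaphthalene-4a-carboxylate | CC(C)=CCC[C@H](C)[C@@H]1C=C[C@]2(C(=O)OC)[C@@H](CC(O[Si](C)(C)C)=CC2)C1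
F4 | step 10 | methyl cis-7-[(2S)-6-methylhept-5-en-2-yl]-2-oxo-1,2,4a,7,8,8a-hexahydronaphthalene-4a-carboxylate | CC(C)=CCC[C@H](C)[C@@H]1C=C[C@]2(C(=O)OC)[C@@H](CC(=O)C=C2)C1
F5 | step 8 | methyl cis-8-ethynyl-8-hydroxy-4-[(2S)-6-methylhept-5-en-2-yl]bicyclo[4.2.0]oct-2-ene-1-carboxylate | CC(C)=CCC[C@H](C)[C@@H]1C=C[C@]2(C(=O)OC)[C@@H](C[C@@]2(O)C#C)C1
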